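**Retrosynthetic overview**
1. Target 12 ⇐ diol 9: one-pot O-acylation with palmitoyl chloride, then dehydration of the tertiary carbinol to the isopropenyl group.
2. Diol 9 ⇐ hydroxy ester 8: the gem-dimethyl carbinol comes from the methyl ester and two equivalents of MeMgBr.
3. Ester 8 ⇐ bromoquinolone 5 + methyl (R)-glycidate 6: the key C3–CH2 bond is made by a light-driven nickel cross-electrophile coupling; 6 supplies the only stereocenter.
4. Bromide 5 ⇐ 3 ⇐ 1 + 2: C3 bromination, O-methylation, and cyclocondensation of the aniline with an active malonate.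
5. Ring order: ring A (benzene) is bought; ring B (pyridone) is the only ring formed, in step 1.

Assumption: 2-methoxy-N-methylaniline, bis(2,4,6-trichlorophenyl) malonate and methyl (2R)-oxirane-2-carboxylate (the L-serine-derived glycidic ester) are taken as commercial.

The target's stereocenter is (R). The C2–O bond of 6 is never broken, so the configuration is carried from 6 through 8, 9 and 11 into 12.

**Step 1**
Reactants: 1 2-methoxy-N-methylaniline; 2 bis(2,4,6-trichlorophenyl) malonate
Product: 3 4-hydroxy-8-methoxy-1-methylquinolin-2(1H)-one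
Conditions: neat, 210 °C, 30 min; Et2O trituration
Reagents that add atoms: none
Why: The activated aryl malonate N-acylates the aniline and the resulting aryl malonanilate cyclises through an acylketene onto the free ortho carbon (thermal malonate cyclocondensation), which builds ring B; no stereocenter is involved.

**Step 2**
Reactants: 3 4-hydroxy-8-methoxy-1-methylquinolin-2(1H)-one
Product: 4 4,8-dimethoxy-1-methylquinolin-2(1H)-one
Conditions: Me2SO4 (1.2 equiv), K2CO3 (2 equiv), acetone, reflux
Reagents that add atoms: dimethyl sulfate, COS(=O)(=O)OC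
Why: The acidic 4-OH (a vinylogous carboxylic acid) is O-methylated by the hard electrophile dimethyl sulfate (Williamson-type O-alkylation), with little C3-methylation.

**Step 3**
Reactants: 4 4,8-dimethoxy-1-methylquinolin-2(1H)-one
Product: 5 3-bromo-4,8-dimethoxy-1-methylquinolin-2(1H)-one
Conditions: NBS (1.05 equiv), MeCN, 0 °C to rt, dark
Reagents that add atoms: N-bromosuccinimide, O=C1CCC(=O)N1Br
Why: C3 is the β-carbon of an enol ether/vinylogous carbamate and is far more nucleophilic than ring A, so electrophilic bromination is regioselective.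

**Step 4**
Reactants: 5 3-bromo-4,8-dimethoxy-1-methylquinolin-2(1H)-one; 6 methyl (2R)-oxirane-2-carboxylate (1.5 equiv)
Product: 8 methyl (2R)-3-(4,8-dimethoxy-1-methyl-2-oxo-1,2-dihydroquinolin-3-yl)-2-hydroxypropanoate, via iodohydrin 7 (not isolated)
Conditions: NiBr2·glyme (10 mol%), 4,4'-di-tert-butyl-2,2'-bipyridine (12 mol%), 4CzIPN [2,4,5,6-tetrakis(carbazol-9-yl)isophthalonitrile] (2 mol%), NaI (50 mol%), Hantzsch ester (1.5 equiv), 2,6-lutidine (1.5 equiv), DMA, 450 nm LEDs, 30 °C
Reagents that add atoms: none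
Why: Proposed new method: an iodide-relay nickel/photoredox cross-electrophile coupling of a 3-bromo-2-quinolone with a glycidic ester, in which lutidinium iodide (formed as the Hantzsch ester is oxidised) opens 6 by SN2 at the unsubstituted C3 to iodohydrin 7 without touching the C2–O bond, photoreduced 4CzIPN takes divalent nickel down to zerovalent nickel that inserts into the C3–Br bond of 5, a monovalent nickel halide abstracts iodine from 7 to give a primary β-hydroxyalkyl radical that is captured at nickel, and reductive elimination from trivalent nickel forges the C3–CH2 bond, so the bought (R) stereocenter, one carbon away from the radical, passes through unchanged; the closest known reaction type is the nickel-catalysed reductive arylation of terminal epoxides under iodide co-catalysis together with nickel/photoredox aryl halide–epoxide couplings, neither shown for glycidic esters or for 3-halo-4-alkoxy-2-quinolones.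

**Step 5**
Reactants: 8 methyl (2R)-3-(4,8-dimethoxy-1-methyl-2-oxo-1,2-dihydroquinolin-3-yl)-2-hydroxypropanoate
Product: 9 3-[(2R)-2,3-dihydroxy-3-methylbutyl]-4,8-dimethoxy-1-methylquinolin-2(1H)-one
Conditions: MeMgBr (3.5 equiv), THF, −20 to 0 °C; aq NH4Cl at 0 °C
Reagents that add atoms: methylmagnesium bromide, C[Mg]Br
Why: Double Grignard addition to the methyl ester gives the tertiary carbinol, while the carbinol is held as its magnesium alkoxide, which blocks α-deprotonation and keeps the (R) configuration; the vinylogous amide of the quinolone is inert at or below 0 °C.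

**Step 6**
Reactants: 9 3-[(2R)-2,3-dihydroxy-3-methylbutyl]-4,8-dimethoxy-1-methylquinolin-2(1H)-one; 10 hexadecanoyl chloride (1.15 equiv)
Product: 12 (2R)-1-(4,8-dimethoxy-1-methyl-2-oxo-1,2-dihydroquinolin-3-yl)-3-methylbut-3-en-2-yl hexadecanoate, via hydroxy palmitate 11 (not isolated)
Conditions: pyridine, DMAP (10 mol%), CH2Cl2, 0 °C to rt; then SOCl2 (2 equiv), −10 to 0 °C
Reagents that add atoms: none
Why: DMAP-catalysed acylation takes the secondary hydroxyl and leaves the tertiary one, whose chlorosulfite then undergoes pyridine-induced E2 elimination toward a methyl group (six accessible hydrogens against one hindered, inductively deactivated hydrogen on the acyloxy carbon), and neither event breaks a bond at the stereocenter (selective acylation followed by SOCl2/pyridine dehydration).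

**Compound list**
1 | 2-methoxy-N-methylaniline | CNc1ccccc1OC | starting material
2 | bis(2,4,6-trichlorophenyl) malonate | O=C(CC(=O)Oc1c(Cl)cc(Cl)cc1Cl)Oc1c(Cl)cc(Cl)cc1Cl | starting material
3 | 4-hydroxy-8-methoxy-1-methylquinolin-2(1H)-one | COc1cccc2c(O)cc(=O)n(C)c12 | intermediate
4 | 4,8-dimethoxy-1-methylquinolin-2(1H)-one | COc1cccc2c(OC)cc(=O)n(C)c12 | intermediate
5 | 3-bromo-4,8-dimethoxy-1-methylquinolin-2(1H)-one | COc1cccc2c(OC)c(Br)c(=O)n(C)c12 | intermediate
6 | methyl (2R)-oxirane-2-carboxylate | COC(=O)[C@H]1CO1 | starting material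
7 | methyl (2S)-2-hydroxy-3-iodopropanoate (iodohydrin; same spatial arrangement as 6, descriptor changes because CH2I outranks the ester) | COC(=O)[C@H](O)CI | intermediate
8 | methyl (2R)-3-(4,8-dimethoxy-1-methyl-2-oxo-1,2-dihydroquinolin-3-yl)-2-hydroxypropanoate | COC(=O)[C@H](O)Cc1c(OC)c2cccc(OC)c2n(C)c1=O | intermediate
9 | 3-[(2R)-2,3-dihydroxy-3-methylbutyl]-4,8-dimethoxy-1-methylquinolin-2(1H)-one | CC(C)(O)[C@H](O)Cc1c(OC)c2cccc(OC)c2n(C)c1=O | intermediate
10 | hexadecanoyl chloride (palmitoyl chloride) | CCCCCCCCCCCCCCCC(=O)Cl | starting material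
11 | (2R)-1-(4,8-dimethoxy-1-methyl-2-oxo-1,2-dihydroquinolin-3-yl)-3-hydroxy-3-methylbutan-2-yl hexadecanoate | CC(C)(O)[C@@H](Cc1c(OC)c2cccc(OC)c2n(C)c1=O)OC(=O)CCCCCCCCCCCCCCC | intermediate
12 | (2R)-1-(4,8-dimethoxy-1-methyl-2-oxo-1,2-dihydroquinolin-3-yl)-3-methylbut-3-en-2-yl hexadecanoate | C=C(C)[C@@H](Cc1c(OC)c2cccc(OC)c2n(C)c1=O)OC(=O)CCCCCCCCCCCCCCC | target

**Step count and risks**
Total steps: 6. Longest linear sequence: 6 (1 → 3 → 4 → 5 → 8 → 9 → 12).

Most likely to fail, first: step 4 (the proposed new coupling). The bromide sits between a carbonyl and a methoxy group, so oxidative addition may be slow. Hydrodebromination back to 4 (which can be re-brominated) and reduction of the iodohydrin to methyl lactate are the expected side paths. The ee of 8 should be checked, because reversible hydrogen abstraction at the captodative C2–H is conceivable. The fallback uses known chemistry, sets out from 5 and comes back at 9. D-malic acid is condensed with 2,2-dimethoxypropane (cat. TsOH) to [(4R)-2,2-dimethyl-5-oxo-1,3-dioxolan-4-yl]acetic acid F1. F1 is esterified with N-hydroxyphthalimide (DIC, cat. DMAP, CH2Cl2) to 1,3-dioxoisoindolin-2-yl [(4R)-2,2-dimethyl-5-oxo-1,3-dioxolan-4-yl]acetate F2. The established nickel-catalysed decarboxylative arylation of N-hydroxyphthalimide esters with aryl halides (NiBr2·glyme, 4,4'-di-tert-butyl-2,2'-bipyridine, Hantzsch ester, NaHCO3, DMA, 390 nm LEDs; the Hantzsch ester–phthalimide ester donor–acceptor pair absorbs the light) joins F2 to 5. This gives (5R)-5-[(4,8-dimethoxy-1-methyl-2-oxo-1,2-dihydroquinolin-3-yl)methyl]-2,2-dimethyl-1,3-dioxolan-4-one F3. Excess MeMgBr (THF, −20 to 0 °C) opens F3 directly to diol 9, and the acetonide carbon is consumed as tert-butoxide.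

Second: step 6 (acylation/dehydration in one pot). The elimination may give some enol ester or tertiary chloride, and the neighbouring acyloxy group can participate. The fallback sets out from 9 and comes back at 12. Diol 9 is converted with net retention into the epoxide 3-{[(2R)-3,3-dimethyloxiran-2-yl]methyl}-4,8-dimethoxy-1-methylquinolin-2(1H)-one F7 by the cyclic orthoacetate/acetoxy bromide sequence (MeC(OMe)3, cat. PPTS; AcBr; then K2CO3, MeOH). Et2Al(TMP), made from Et2AlCl and LiTMP, in toluene at 0 °C isomerises F7 by syn removal of a methyl proton, which can only give the isopropenyl carbinol 3-[(2R)-2-hydroxy-3-methylbut-3-en-1-yl]-4,8-dimethoxy-1-methylquinolin-2(1H)-one F8. F8 is acylated with 10 (pyridine, DMAP, CH2Cl2) to 12.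

Third: step 5 (excess Grignard). The secondary or tertiary alkoxide next to the C4 methoxy group could close to a dihydrofuro- or pyrano-quinolone with loss of methoxide, or the addition could stall. The fallback sets out from 8 and comes back at 12, and also avoids the dehydration. Ester 8 is converted with MeNHOMe·HCl and AlMe3 (CH2Cl2, 0 °C to rt) into the Weinreb amide (2R)-3-(4,8-dimethoxy-1-methyl-2-oxo-1,2-dihydroquinolin-3-yl)-2-hydroxy-N-methoxy-N-methylpropanamide F4. MeMgBr (2.2 equiv, THF, −78 to 0 °C) gives the hydroxy ketone 3-[(2R)-2-hydroxy-3-oxobutyl]-4,8-dimethoxy-1-methylquinolin-2(1H)-one F5. Acylation with 10 (pyridine, DMAP) gives (2R)-1-(4,8-dimethoxy-1-methyl-2-oxo-1,2-dihydroquinolin-3-yl)-3-oxobutan-2-yl hexadecanoate F6. Non-basic Takai–Lombardo methylenation (Zn, CH2Br2, TiCl4, THF/CH2Cl2, 0 °C to rt) converts the ketone of F6 into the alkene of 12 without touching the esters or the stereocenter.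

**Further compounds**
F1 | step 4 | [(4R)-2,2-dimethyl-5-oxo-1,3-dioxolan-4-yl]acetic acid | CC1(C)O[C@H](CC(=O)O)C(=O)O1
F2 | step 4 | 1,3-dioxoisoindolin-2-yl [(4R)-2,2-dimethyl-5-oxo-1,3-dioxolan-4-yl]acetate | CC1(C)O[C@H](CC(=O)ON2C(=O)c3ccccc3C2=O)C(=O)O1
F3 | step 4 | (5R)-5-[(4,8-dimethoxy-1-methyl-2-oxo-1,2-dihydroquinolin-3-yl)methyl]-2,2-dimethyl-1,3-dioxolan-4-one | CC1(C)O[C@H](Cc2c(OC)c3cccc(OC)c3n(C)c2=O)C(=O)O1
F4 | step 5 | (2R)-3-(4,8-dimethoxy-1-methyl-2-oxo-1,2-dihydroquinolin-3-yl)-2-hydroxy-N-methoxy-N-methylpropanamide | CON(C)C(=O)[C@H](O)Cc1c(OC)c2cccc(OC)c2n(C)c1=O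
F5 | step 5 | 3-[(2R)-2-hydroxy-3-oxobutyl]-4,8-dimethoxy-1-methylquinolin-2(1H)-one | CC(=O)[C@H](O)Cc1c(OC)c2cccc(OC)c2n(C)c1=O
F6 | step 5 | (2R)-1-(4,8-dimethoxy-1-methyl-2-oxo-1,2-dihydroquinolin-3-yl)-3-oxobutan-2-yl hexadecanoate | CC(=O)[C@@H](Cc1c(OC)c2cccc(OC)c2n(C)c1=O)OC(=O)CCCCCCCCCCCCCCC
F7 | step 6 | 3-{[(2R)-3,3-dimethyloxiran-2-yl]methyl}-4,8-dimethoxy-1-methylquinolin-2(1H)-one | CC3(C)O[C@@H]3Cc1c(OC)c2cccc(OC)c2n(C)c1=O
F8 | step 6 | 3-[(2R)-2-hydroxy-3-methylbut-3-en-1-yl]-4,8-dimethoxy-1-methylquinolin-2(1H)-one | C=C(C)[C@H](O)Cc1c(OC)c2cccc(OC)c2n(C)c1=O
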